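## Structural features

The target is a (2S)-flavanone. Ring A (a benzene ring) is fused to ring C (a dihydropyranone), and C2 of ring C carries ring B, a 4-methoxyphenyl group. Ring A is a phloroglucinol nucleus with free hydroxyls at C5 and C7, a 3-methylbut-2-enyl (prenyl) chain at C6 between them, and hydrogen only at C8. C2 is the only stereocentre and has no stereogenic neighbour. It is a benzylic aryl-ether carbon β to the C4 ketone, so it is erased by retro-oxa-Michael opening to the 2'-hydroxychalcone under base, and more slowly under strong acid or light. The anisyl group also makes the C2–O1 bond ionisable. The prenyl alkene flanked by two phenols is the second fragile element: acid can close it onto either hydroxyl to a dimethylchroman, and it excludes hydrogenolysis, strong oxidants and hard Lewis acids late in the route. The real difficulties are absolute control at an isolated, labile C2 and placing the prenyl group at C6 and not at C8, which acylphloroglucinol routes do not do cleanly. The key step uses two features. The O1–C2 unit is an aryl benzyl ether whose C2 can become an anisyl-stabilised oxocarbenium ion. O1 also sits on a ring A precursor with a mirror plane through O1 and the prenyl-bearing carbon, so the two carbons ortho to O1 (future C4a and C8) are equivalent and ring closure can only give the 6-prenyl isomer.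

Check of the structures: the phenoxy carbons of 12 map onto 16 and 18 as C1→C8a, C2→C4a, C3/C5→C5/C7, C4→C6, and the descriptor at C2 is S in 15, 16, 17 and 18 (O1 > C1' > C3 > H). No correction is needed. The acetate is kept as leaving group by design: a mixed methyl aryl acetal would ionise with loss of the phenol, whereas acetate leaves in preference to the aryloxide. The methoxymethyl ethers are kept because they come off in the same acid step as the ketal, so the base-labile flavanone never meets fluoride.

## Logic of the disconnections

18 ⇒ 16. No skeletal bond is cut. The C4 carbonyl is taken back to a dimethyl ketal and the C5 and C7 hydroxyls to methoxymethyl ethers, with 17 as the stage in between. All three masks are acetals, so one dilute-acid operation releases the target and the flavanone never sees base. The demand on the forward step is an acid mild enough to leave the prenyl alkene and the C2–O1 bond alone.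

16 ⇒ 12 + 13. The C2–C3 and C4–C4a bonds are cut, which removes ring C and the only stereocentre in one move. What remains is a racemic, symmetric aryl acetoxy acetal 12 and a two-carbon partner 13 that delivers C3 and C4 at the ketone oxidation level. The gain is large: the absolute configuration is no longer carried by any intermediate, and the 6- versus 8-prenyl question is removed by symmetry. The demand is that a chiral counter-anion alone distinguishes the two faces of a planar C2, that the acetoxy acetal ionises in preference to the two methoxymethyl acetals, and that the second cation closes onto ring A before it is quenched.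

12 ⇒ 11. The C2–OAc bond is traced back to a C2–CO2H bond. A carboxyl group is a stable placeholder for the leaving group and turns the labile acetal into an ordinary α-aryloxy acid until the last moment. The demand is an oxidative decarboxylation that proceeds at or below room temperature and spares the prenyl alkene.

11 ⇒ 7 + 9 (through 10). The O1–C2 ether bond is cut. This separates the ring A phenol from the ring B/C2 unit as a phenoxide and an activated secondary bromide. The demand is O-alkylation and not C-alkylation of an electron-rich phenoxide, followed by ester hydrolysis in the same pot.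

9 ⇒ 8. The C–Br bond is cut. 8 is a commercial ester, and the forward step must brominate the benzylic α-carbon and not the anisyl ring.

7 ⇒ 6 ⇒ 3 + 4 (through 5). The aryl–CH2 bond of the prenyl group is cut, and the free phenol is taken back to its silyl ether. The position between two methoxymethyl ethers is the one a lithium base finds by double coordination, so the prenyl group enters with complete site control. The demand is metalation at that carbon only and coupling without allylic transposition.

3 ⇒ 2 ⇒ 1. The two O–CH2 bonds and the O–Si bond are cut. The three equal hydroxyls of 1 are told apart by a statistical mono-silylation, and the silyl ether later marks the oxygen that becomes O1. The demand is a separable mono-ether, which an excess of cheap 1 secures.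

## Other disconnections considered

Alternative 1: The whole of ring A is removed: C4a–C5, C5–C6 and C7–C8 from a benzannulation and C8–C8a from a Wolff shift. This leaves a chiral diazoketone A1, (S)-6-(2-diazoacetyl)-2-(4-methoxyphenyl)-2,3-dihydro-4H-pyran-4-one, and the siloxyalkyne A2, triisopropyl[(5-methylhex-4-en-1-yn-1-yl)oxy]silane. In the forward direction, irradiation of A1 would give a vinylketene. This should add A2 in a [2+2] sense, open, reclose by six-electron electrocyclisation and tautomerise to A3, (S)-5-hydroxy-6-prenyl-7-(triisopropylsilyloxy)-4'-methoxyflavanone, and desilylation would finish.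
- In favour: the 5-hydroxy/6-prenyl/7-oxygen pattern is fixed by the alkyne and the ketene carbon, so on prenyl placement it is the equal of the chosen plan. C2 would come from a hetero-Diels–Alder reaction of an established catalytic asymmetric type, which is better precedented than the counter-anion step of the chosen plan.
- Against: C2 would have to survive light and several thermal pericyclic events as a β-aryloxy ketone, and such ketones open photochemically and thermally, which would erase the stereocentre. The vinylketene is part of a vinylogous ester, an unusual partner for this annulation. A1 and A2 each need several steps with diazo and ynolate chemistry, so the count to A3 exceeds the seven steps to 12. The final fluoride step exposes a base-sensitive flavanone.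
- Mechanistically, four pericyclic events must succeed in sequence here, against two polar bond formations in the chosen plan.

Alternative 2: O1–C8a and C4–C4a are cut. Fluoride would release a 3-alkoxyaryne from the silyl triflate A4, 3,5-bis(methoxymethoxy)-4-prenyl-2-(trimethylsilyl)phenyl trifluoromethanesulfonate. The alkoxide of A5, methyl (S)-3-hydroxy-3-(4-methoxyphenyl)propanoate, should add at C8a, the carbon remote from the C5 alkoxy group. The C4a anion would then close on the ester to give A6, (S)-5,7-bis(methoxymethoxy)-6-prenyl-4'-methoxyflavanone, which is the same compound as 17.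
- In favour: the stereocentre arrives ready-made in A5, which is accessible by asymmetric reduction of the β-keto ester, and is not a reacting centre in the annulation. On certainty of absolute configuration this is better than the chosen plan. The endgame from A6 is identical to that from 17, so the two plans are equal there, and the route is convergent.
- Against: the alkoxide of A5 is set up for retro-aldol cleavage and β-elimination. The aryl anion may be protonated before it acylates. The basic fluoride medium is the condition under which the product opens by β-elimination of the phenoxide and loses C2. A4 has to be made from 7 in about three further steps (ortho-bromination, silyl installation, triflation), so the sequence is longer than 7 → 12.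
- Site selectivity depends on the directing effect of one alkoxy group, where the chosen plan needs none.

Alternative 3: Only C2–C3 is cut. Rh2(PTTL)4, a chiral dirhodium tetracarboxylate of the appropriate handedness, would decompose the diazoketone A7, 2-diazo-1-[2-(4-methoxybenzyloxy)-6-(tert-butyldimethylsilyloxy)-5-prenyl-4-(triisopropylsilyloxy)phenyl]ethanone. The carbenoid at C3 would insert into one of the two enantiotopic benzylic O–CH2 hydrogens to give A8, (S)-5-(tert-butyldimethylsilyloxy)-6-prenyl-7-(triisopropylsilyloxy)-4'-methoxyflavanone.
- In favour: the precursor is an ordinary aryl 4-methoxybenzyl ether, far more robust than the acetoxy acetal 12, which is a better point. One catalytic step closes ring C and sets C2, as in the chosen plan, so the two are equal in concept. The catalyst class is established for insertion next to ether oxygen, which is better precedent.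
- Against: the carbenoid is of the acceptor-only kind, the least selective class. The ether oxygen can attack it to give an oxonium ylide and, after 1,2-shift, a five-membered ring. The prenyl alkene invites cyclopropanation and the anisyl ring aromatic cycloaddition, and six-membered insertion is less favoured than five-membered. A7 needs an unsymmetrical ring A with two different silyl ethers and a hindered 2,6-dioxygenated benzoic acid turned into a diazoketone, which costs more steps than the symmetric 7. Two silyl ethers must then leave with fluoride.
- The weak point here is chemoselectivity, whereas in the chosen plan it is enantioselectivity.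

Key step: step 8

Assumption: the catalyst is the N-triflyl imidodiphosphorimidate (IDPi) acid built from two 3,3'-bis[3,5-bis(trifluoromethyl)phenyl]-1,1'-bi-2-naphthol units. The route is written for the enantiomer that opens the Si face of C2; the sense of induction cannot be derived in advance, and that enantiomer would be identified in the first screen.

## Route

Step 1
Reactants: 1 phloroglucinol (benzene-1,3,5-triol)
Product: 2 5-(triisopropylsilyloxy)benzene-1,3-diol
Conditions: TIPSCl (1 equiv), imidazole, DMF, 0 °C to rt; 1 in threefold excess
Reagents that add atoms: triisopropylsilyl chloride, CC(C)[Si](Cl)(C(C)C)C(C)C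
Why: O-silylation of a phenol; the three hydroxyls are equivalent, so the mono-ether is favoured statistically by the excess of water-soluble 1, which is washed out.

Step 2
Reactants: 2 5-(triisopropylsilyloxy)benzene-1,3-diol
Product: 3 1,3-bis(methoxymethoxy)-5-(triisopropylsilyloxy)benzene
Conditions: MOMCl (2.6 equiv), i-Pr2NEt, CH2Cl2, 0 °C to rt
Reagents that add atoms: chloromethyl methyl ether, COCCl
Why: Williamson-type O-alkylation of both phenols with an α-chloro ether under amine base; the hindered aryl silyl ether is inert to these conditions.

Step 3
Reactants: 3 1,3-bis(methoxymethoxy)-5-(triisopropylsilyloxy)benzene; 4 prenyl bromide (1-bromo-3-methylbut-2-ene)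
Product: 6 [3,5-bis(methoxymethoxy)-4-(3-methylbut-2-en-1-yl)phenoxy]triisopropylsilane, via 2,6-bis(methoxymethoxy)-4-(triisopropylsilyloxy)phenyllithium 5 (not isolated)
Conditions: n-BuLi (1.2 equiv), THF, 0 °C; CuI (10 mol%), then 4, –78 °C to rt
Reagents that add atoms: none
Why: Directed ortho-metalation: the hydrogen between the two methoxymethoxy groups is removed through double coordination of lithium, while the bulky silyloxy group does not direct; copper-catalysed coupling of 5 with the primary allylic bromide should give the linear prenyl arene.

Step 4
Reactants: 6 [3,5-bis(methoxymethoxy)-4-(3-methylbut-2-en-1-yl)phenoxy]triisopropylsilane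
Product: 7 3,5-bis(methoxymethoxy)-4-(3-methylbut-2-en-1-yl)phenol
Conditions: TBAF, AcOH (1:1), THF, 0 °C to rt
Reagents that add atoms: none
Why: Fluoride cleavage of an aryl silyl ether; the acetic acid buffer keeps the electron-rich phenoxide from building up, and MOM ethers and the alkene are inert.

Step 5
Reactants: 8 methyl 2-(4-methoxyphenyl)acetate
Product: 9 methyl 2-bromo-2-(4-methoxyphenyl)acetate (racemic)
Conditions: NBS, AIBN (cat.), PhCF3, 80 °C
Reagents that add atoms: N-bromosuccinimide, O=C1CCC(=O)N1Br
Why: Wohl–Ziegler radical bromination at the position that is both benzylic and α to the ester; non-polar radical conditions disfavour ionic bromination of the anisyl ring.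

Step 6
Reactants: 7 3,5-bis(methoxymethoxy)-4-(3-methylbut-2-en-1-yl)phenol; 9 methyl 2-bromo-2-(4-methoxyphenyl)acetate
Product: 11 2-[3,5-bis(methoxymethoxy)-4-(3-methylbut-2-en-1-yl)phenoxy]-2-(4-methoxyphenyl)acetic acid (racemic), via methyl 2-[3,5-bis(methoxymethoxy)-4-prenylphenoxy]-2-(4-methoxyphenyl)acetate 10 (not isolated)
Conditions: K2CO3, DMF, rt; then LiOH, H2O/MeOH, rt; cold 1 M HCl to pH 4
Reagents that add atoms: lithium hydroxide, [Li+].[OH-]
Why: Williamson etherification of the phenoxide with an activated α-bromo ester in a dipolar aprotic solvent (O-alkylation favoured), then saponification in the same pot; brief cold acidification to pH 4 leaves the MOM ethers intact.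

Step 7
Reactants: 11 2-[3,5-bis(methoxymethoxy)-4-(3-methylbut-2-en-1-yl)phenoxy]-2-(4-methoxyphenyl)acetic acid
Product: 12 [3,5-bis(methoxymethoxy)-4-(3-methylbut-2-en-1-yl)phenoxy](4-methoxyphenyl)methyl acetate (racemic)
Conditions: Pb(OAc)4 (1.2 equiv), pyridine, THF, 0 °C to rt
Reagents that add atoms: lead tetraacetate, CC(=O)O[Pb](OC(C)=O)(OC(C)=O)OC(C)=O
Why: Oxidative decarboxylation of an α-aryloxy acid by tetravalent lead; the carboxylate bound to lead loses CO2 to a cation stabilised by both the aryloxy and anisyl groups, which acetate captures, so the reaction should run cold and faster than any attack on the alkene; pyridine keeps the medium non-acidic for the labile product.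

Step 8
Reactants: 12 [3,5-bis(methoxymethoxy)-4-(3-methylbut-2-en-1-yl)phenoxy](4-methoxyphenyl)methyl acetate; 13 1,1-dimethoxyethene
Product: 16 (S)-4,4-dimethoxy-5,7-bis(methoxymethoxy)-6-prenyl-4'-methoxyflavan, via aryloxycarbenium ion 14 (not isolated), via (S)-dimethoxycarbenium ion 15 (not isolated)
Conditions: IDPi acid (N-triflyl, 3,3'-Ar = 3,5-(CF3)2C6H3; 5 mol%; enantiomer as required for (S)-16), 13 (3 equiv), toluene, –78 °C; Et3N quench
Reagents that add atoms: none
Why: Proposed new method: the confined acid (directly, or through the 1,1-dimethoxyethyl cation it forms with 13) takes acetate from either enantiomer of 12 and leaves the planar, anisyl-stabilised ion 14 paired with the chiral anion, so the racemate converges on one intermediate. The CH2 terminus of 13 then adds to C2 of 14 inside the anion pocket on the Si face (O1 > C1' > H), which sets C2 as S and gives the dialkoxycarbenium ion 15. Ring C closes by intramolecular Friedel–Crafts attack of C4a, which is ortho to O1 and carries oxygens ortho and para to it, on C4 of 15; this is a six-membered closure in which the C4a–C8a bond of ring A becomes part of the new ring, and loss of the ring proton returns the acid and leaves C4 as its dimethyl ketal. The closest known reaction types are the oxa-Povarov annulation of aryl oxocarbenium ions with alkenes under achiral Lewis acids and imidodiphosphorimidate counter-anion control of additions to oxocarbenium ions; neither has been run with a ketene acetal as two-carbon partner on an acyclic aryl oxocarbenium ion. C2 is controlled by the catalyst alone, and C4 bears two identical methoxy groups and is not stereogenic. The step needs enantioface selectivity at C2, which only the anion can supply. It needs ionisation of the acetoxy acetal before the two MOM acetals, which the better leaving group, the anisyl stabilisation and the low temperature should secure. It needs attack by 13 and not by the prenyl alkene, which the far higher nucleophilicity and the excess of 13 should secure, and ring closure raises no site question because C4a and C8 are related by the mirror plane of the aryloxy group. The acetic acid released is taken up by a second equivalent of 13 as methyl acetate, so no nucleophilic acid builds up beside 15.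

Step 9
Reactants: 16 (S)-4,4-dimethoxy-5,7-bis(methoxymethoxy)-6-prenyl-4'-methoxyflavan
Product: 18 (2S)-5,7-dihydroxy-2-(4-methoxyphenyl)-6-(3-methylbut-2-en-1-yl)chroman-4-one (CNP0279348.1), via (S)-5,7-bis(methoxymethoxy)-6-prenyl-4'-methoxyflavanone 17 (not isolated)
Conditions: aq. HCl (3 M), MeOH, rt to 40 °C
Reagents that add atoms: water, O
Why: Acid-catalysed acetal hydrolysis: the ketal opens first to ketone 17, then both MOM ethers are hydrolysed; C2 is not a reacting centre, and mild dilute acid should be slow to open ring C or to add the phenols across the prenyl alkene.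

## Compound list

1 | phloroglucinol (benzene-1,3,5-triol) | Oc1cc(O)cc(O)c1 | starting material
2 | 5-(triisopropylsilyloxy)benzene-1,3-diol | CC(C)[Si](Oc1cc(O)cc(O)c1)(C(C)C)C(C)C | intermediate
3 | 1,3-bis(methoxymethoxy)-5-(triisopropylsilyloxy)benzene | COCOc1cc(OCOC)cc(O[Si](C(C)C)(C(C)C)C(C)C)c1 | intermediate
4 | prenyl bromide (1-bromo-3-methylbut-2-ene) | CC(C)=CCBr | starting material
5 | 2,6-bis(methoxymethoxy)-4-(triisopropylsilyloxy)phenyllithium | [Li]c1c(OCOC)cc(O[Si](C(C)C)(C(C)C)C(C)C)cc1OCOC | intermediate
6 | [3,5-bis(methoxymethoxy)-4-(3-methylbut-2-en-1-yl)phenoxy]triisopropylsilane | COCOc1cc(O[Si](C(C)C)(C(C)C)C(C)C)cc(OCOC)c1CC=C(C)C | intermediate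
7 | 3,5-bis(methoxymethoxy)-4-(3-methylbut-2-en-1-yl)phenol | COCOc1cc(O)cc(OCOC)c1CC=C(C)C | intermediate
8 | methyl 2-(4-methoxyphenyl)acetate | COC(=O)Cc1ccc(OC)cc1 | starting material
9 | methyl 2-bromo-2-(4-methoxyphenyl)acetate (racemic) | COC(=O)C(Br)c1ccc(OC)cc1 | intermediate
10 | methyl 2-[3,5-bis(methoxymethoxy)-4-(3-methylbut-2-en-1-yl)phenoxy]-2-(4-methoxyphenyl)acetate (racemic) | COC(=O)C(Oc1cc(OCOC)c(CC=C(C)C)c(OCOC)c1)c1ccc(OC)cc1 | intermediate
11 | 2-[3,5-bis(methoxymethoxy)-4-(3-methylbut-2-en-1-yl)phenoxy]-2-(4-methoxyphenyl)acetic acid (racemic) | OC(=O)C(Oc1cc(OCOC)c(CC=C(C)C)c(OCOC)c1)c1ccc(OC)cc1 | intermediate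
12 | [3,5-bis(methoxymethoxy)-4-(3-methylbut-2-en-1-yl)phenoxy](4-methoxyphenyl)methyl acetate (racemic) | CC(=O)OC(Oc1cc(OCOC)c(CC=C(C)C)c(OCOC)c1)c1ccc(OC)cc1 | intermediate
13 | 1,1-dimethoxyethene | C=C(OC)OC | starting material
14 | [3,5-bis(methoxymethoxy)-4-prenylphenyl][(4-methoxyphenyl)methylidene]oxonium, paired with the chiral anion | COc1ccc(C=[O+]c2cc(OCOC)c(CC=C(C)C)c(OCOC)c2)cc1 | intermediate
15 | (S)-{3-[3,5-bis(methoxymethoxy)-4-prenylphenoxy]-1-methoxy-3-(4-methoxyphenyl)propylidene}(methyl)oxonium | COc1ccc([C@H](CC(OC)=[O+]C)Oc2cc(OCOC)c(CC=C(C)C)c(OCOC)c2)cc1 | intermediate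
16 | (S)-4,4-dimethoxy-5,7-bis(methoxymethoxy)-6-prenyl-4'-methoxyflavan | COc1ccc([C@@H]2CC(OC)(OC)c3c(cc(OCOC)c(CC=C(C)C)c3OCOC)O2)cc1 | intermediate
17 | (S)-5,7-bis(methoxymethoxy)-6-prenyl-4'-methoxyflavanone | COc1ccc([C@@H]2CC(=O)c3c(cc(OCOC)c(CC=C(C)C)c3OCOC)O2)cc1 | intermediate
18 | (2S)-5,7-dihydroxy-2-(4-methoxyphenyl)-6-(3-methylbut-2-en-1-yl)chroman-4-one (CNP0279348.1) | COc1ccc([C@@H]2CC(=O)c3c(cc(O)c(CC=C(C)C)c3O)O2)cc1 | target

## Step count and least certain steps

Total: 9 steps. Longest linear sequence: 8 steps (steps 1, 2, 3, 4, 6, 7, 8, 9 from 1); step 5 is a one-step branch.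

Step 8 (key step, proposed new method). Several things may go wrong.
- Enantioface discrimination may be poor, because the acyclic ion 14 can adopt two geometries about its C=O bond and may sit loosely in the anion pocket.
- Ion 15 may be demethylated by acetate or by the anion before ring A attacks, which stops the sequence at an open-chain ester.
- The product may ionise again under the strong acid, at the ketal or at C2–O1, leading to a second addition of 13 or to erosion of configuration.
- A MOM acetal may ionise in competition.

The fallback uses known chemistry and sets out from 7.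
- Magnesium-mediated ortho-formylation (MgCl2, Et3N, paraformaldehyde, MeCN, reflux) should give 6-hydroxy-2,4-bis(methoxymethoxy)-3-prenylbenzaldehyde F1; either ortho carbon gives the same product.
- Addition of ethynylmagnesium bromide (HC≡CMgBr, excess, THF, 0 °C) gives 1-[6-hydroxy-2,4-bis(methoxymethoxy)-3-prenylphenyl]prop-2-yn-1-ol F2.
- Oxidation with MnO2 in CH2Cl2 gives 1-[6-hydroxy-2,4-bis(methoxymethoxy)-3-prenylphenyl]prop-2-yn-1-one F3, and Et2NH in EtOH closes it through the enaminone to 5,7-bis(methoxymethoxy)-6-prenyl-4H-chromen-4-one F4.
- Asymmetric 1,4-addition of 4-methoxyphenylboronic acid to F4 with a monovalent rhodium catalyst ([Rh(OH)(cod)]2 and a chiral diene or electron-poor chiral bisphosphine, the enantiomer chosen to give S) returns to the route at 17, which is carried to 18 under the conditions of step 9.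

Step 7. The cation formed on decarboxylation may be captured by the electron-rich ring of a second molecule instead of by acetate, tetravalent lead may attack the prenyl alkene, or the acetoxy acetal may hydrolyse during isolation. The fallback avoids oxidation and sets out from 7. Acylation with 4-methoxybenzoyl chloride (Et3N, DMAP, CH2Cl2) gives 3,5-bis(methoxymethoxy)-4-prenylphenyl 4-methoxybenzoate F5. Reductive acetylation of this ester (i-Bu2AlH, CH2Cl2, –78 °C; then Ac2O, pyridine, DMAP, –78 °C to rt) traps the aluminium hemiacetal as its acetate and returns to the route at 12. The weak point of this fallback is collapse of the hemiacetal with loss of the aryloxide before acetylation.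

Step 3. Metalation may also occur next to the silyl ether and be followed by silyl migration to carbon, and the coupling may go with allylic transposition to the 1,1-dimethylallyl isomer. The fallback introduces the prenyl group before any protecting group and sets out from 1. C-prenylation with 4 (DBU, THF, or aqueous KOH) gives 2-prenylbenzene-1,3,5-triol F6. Silylation of the one unhindered hydroxyl para to the prenyl group (TIPSCl, imidazole, DMF, 0 °C) gives 2-prenyl-5-(triisopropylsilyloxy)benzene-1,3-diol F7. MOMCl with i-Pr2NEt returns to the route at 6.

Step 9. Acid may add a freed phenol across the prenyl alkene to a dimethylchroman, ring C may open and reclose with partial loss of configuration, or the C7 MOM ether may be removed incompletely. The fallback separates the two events and avoids free strong protic acid. It sets out from 16: PPTS in wet acetone at rt releases and isolates 17, and ZnBr2 with n-PrSH in CH2Cl2 at 0 °C (Lewis-acid activation with capture of the methoxymethyl group by the thiol) removes both MOM groups and comes back to the route at 18.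

## Further compounds

F1 | step 8 | 6-hydroxy-2,4-bis(methoxymethoxy)-3-(3-methylbut-2-en-1-yl)benzaldehyde | O=Cc1c(O)cc(OCOC)c(CC=C(C)C)c1OCOC
F2 | step 8 | 1-[6-hydroxy-2,4-bis(methoxymethoxy)-3-(3-methylbut-2-en-1-yl)phenyl]prop-2-yn-1-ol (racemic) | C#CC(O)c1c(O)cc(OCOC)c(CC=C(C)C)c1OCOC
F3 | step 8 | 1-[6-hydroxy-2,4-bis(methoxymethoxy)-3-(3-methylbut-2-en-1-yl)phenyl]prop-2-yn-1-one | C#CC(=O)c1c(O)cc(OCOC)c(CC=C(C)C)c1OCOC
F4 | step 8 | 5,7-bis(methoxymethoxy)-6-(3-methylbut-2-en-1-yl)-4H-chromen-4-one | O=c1ccoc2cc(OCOC)c(CC=C(C)C)c(OCOC)c12
F5 | step 7 | 3,5-bis(methoxymethoxy)-4-(3-methylbut-2-en-1-yl)phenyl 4-methoxybenzoate | COc1ccc(C(=O)Oc2cc(OCOC)c(CC=C(C)C)c(OCOC)c2)cc1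
F6 | step 3 | 2-(3-methylbut-2-en-1-yl)benzene-1,3,5-triol | CC(C)=CCc1c(O)cc(O)cc1O
F7 | step 3 | 2-(3-methylbut-2-en-1-yl)-5-(triisopropylsilyloxy)benzene-1,3-diol | CC(C)=CCc1c(O)cc(O[Si](C(C)C)(C(C)C)C(C)C)cc1O
F0 | step 9 | none | none
A1 | alternative 1 | (S)-6-(2-diazoacetyl)-2-(4-methoxyphenyl)-2,3-dihydro-4H-pyran-4-one | COc1ccc([C@@H]2CC(=O)C=C(C(=O)C=[N+]=[N-])O2)cc1
A2 | alternative 1 | triisopropyl[(5-methylhex-4-en-1-yn-1-yl)oxy]silane | CC(C)=CCC#CO[Si](C(C)C)(C(C)C)C(C)C
A3 | alternative 1 | (S)-5-hydroxy-6-prenyl-7-(triisopropylsilyloxy)-4'-methoxyflavanone | COc1ccc([C@@H]2CC(=O)c3c(cc(O[Si](C(C)C)(C(C)C)C(C)C)c(CC=C(C)C)c3O)O2)cc1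
A4 | alternative 2 | 3,5-bis(methoxymethoxy)-4-(3-methylbut-2-en-1-yl)-2-(trimethylsilyl)phenyl trifluoromethanesulfonate | C[Si](C)(C)c1c(OS(=O)(=O)C(F)(F)F)cc(OCOC)c(CC=C(C)C)c1OCOC
A5 | alternative 2 | methyl (S)-3-hydroxy-3-(4-methoxyphenyl)propanoate | COC(=O)C[C@H](O)c1ccc(OC)cc1
A6 | alternative 2 | (S)-5,7-bis(methoxymethoxy)-6-prenyl-4'-methoxyflavanone | COc1ccc([C@@H]2CC(=O)c3c(cc(OCOC)c(CC=C(C)C)c3OCOC)O2)cc1
A7 | alternative 3 | 2-diazo-1-[2-(4-methoxybenzyloxy)-6-(tert-butyldimethylsilyloxy)-5-(3-methylbut-2-en-1-yl)-4-(triisopropylsilyloxy)phenyl]ethanone | COc1ccc(COc2cc(O[Si](C(C)C)(C(C)C)C(C)C)c(CC=C(C)C)c(O[Si](C)(C)C(C)(C)C)c2C(=O)C=[N+]=[N-])cc1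
A8 | alternative 3 | (S)-5-(tert-butyldimethylsilyloxy)-6-prenyl-7-(triisopropylsilyloxy)-4'-methoxyflavanone | COc1ccc([C@@H]2CC(=O)c3c(cc(O[Si](C(C)C)(C(C)C)C(C)C)c(CC=C(C)C)c3O[Si](C)(C)C(C)(C)C)O2)cc1
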